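**Plan**

- Locants: oxolane O1, C2 (bears ring A), C3 (bears C9H2OH), C4 (bears C7H2, joined to C6'), C5; dihydrobenzofuran O1', C2' (bears ring C), C3' (bears C9'H2OH), C3a', C4' (OMe), C5', C6', C7', C7a'; ring B is the benzo ring.
- Enabling feature: C2' is a benzylic, oxygen-bearing CH and C3' carries the one-carbon group C9'. C2'–C3' is therefore cut first, to a diazoacetate carbon on C3a' and the OCH2 of a 4-benzyloxy-3-methoxybenzyl ether on the C7a' oxygen.
- Further cuts, in order: C7–C6' (sp3–sp2 cross-coupling); the benzyl ether O–CH2 and the C3a'–CH2 bond on ring B; C3–C4 of the oxolane (radical closure of an epoxy propargyl ether).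
- Forward: the oxolane closes first (titanocene radical cyclisation). Ring B is dressed separately. The halves are joined by B-alkyl Suzuki coupling. The dihydrofuran ring then closes by carbenoid C–H insertion, and reduction and hydrogenolysis finish the synthesis.
- Stereochemistry: C2 from a Sharpless kinetic resolution; C3 from the trans-selective radical cyclisation; C4 from hydroboration anti to the C3 substituent; C2' from the chiral dirhodium carboxylate; C3' from base equilibration to trans.

Key step: step 14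

The sense of induction of Rh2(PTTL)4 is not assigned in advance; whichever enantiomer of the catalyst delivers the 2'S centre is taken.

Abbreviations: ArA = 3-(benzyloxy)-4-methoxyphenyl (ring A); ArC = 4-(benzyloxy)-3-methoxyphenyl (ring C); Piv = 2,2-dimethylpropanoyl; MOM = methoxymethyl. Names use the locants of the plan. Compounds 1, 8 and 14 are catalogue compounds (1 and 14 are the O-benzyl ethers of isovanillin and vanillyl alcohol).

**Route**

Step 1
Reactants: 1 3-(benzyloxy)-4-methoxybenzaldehyde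
Product: 2 rac-1-ArA-prop-2-en-1-ol
Conditions: CH2=CHMgBr, THF, −78 → 0 °C
Reagents that add atoms: vinylmagnesium bromide, C=C[Mg]Br
Why: Grignard 1,2-addition to the aldehyde gives the racemic aryl vinyl carbinol.

Step 2
Reactants: 2 rac-1-ArA-prop-2-en-1-ol
Product: 3 (1R)-1-ArA-prop-2-en-1-ol
Conditions: Ti(OiPr)4 (cat.), D-(−)-DIPT (cat.), t-BuOOH (0.6 equiv), 4 Å MS, CH2Cl2, −20 °C
Reagents that add atoms: none
Why: Sharpless kinetic resolution: the Ti(OiPr)4/D-(−)-DIPT catalyst should epoxidise the (S)-alcohol much faster (to the erythro epoxy alcohol), so the unreacted (R)-alcohol, the future C2, should be recovered in high enantiomeric purity past half conversion.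

Step 3
Reactants: 3 (1R)-1-ArA-prop-2-en-1-ol
Product: 4 (1R)-1-ArA-1-(prop-2-yn-1-yloxy)prop-2-ene
Conditions: NaH, HC≡CCH2Br, Bu4NI (cat.), THF, 0 °C → rt
Reagents that add atoms: propargyl bromide, C#CCBr
Why: Williamson ether synthesis: the sodium alkoxide displaces the propargylic bromide (SN2) without touching the stereocentre.

Step 4
Reactants: 4 (1R)-1-ArA-1-(prop-2-yn-1-yloxy)prop-2-ene
Product: 5 2-[(S)-ArA(prop-2-yn-1-yloxy)methyl]oxirane (both oxirane epimers; the benzylic centre is unchanged in space and S only by priority change)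
Conditions: mCPBA, NaHCO3, CH2Cl2, 0 °C → rt
Reagents that add atoms: 3-chloroperoxybenzoic acid, OOC(=O)c1cccc(Cl)c1
Why: Prilezhaev epoxidation of the terminal alkene, which reacts with peracid far faster than the terminal alkyne; the new oxirane centre is erased in the next step, so both epimers are used.

Step 5
Reactants: 5 2-[(S)-ArA(prop-2-yn-1-yloxy)methyl]oxirane
Product: 6 [(2R,3S)-2-ArA-4-methylideneoxolan-3-yl]methanol
Conditions: Cp2TiCl2, Zn, THF, rt (Cp2TiCl solution added dropwise to 5); then aq. HCl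
Reagents that add atoms: none
Why: Nugent–RajanBabu reaction: Cp2TiCl (trivalent titanium) opens the epoxide homolytically to the secondary β-titanoxy radical at C3, which cyclises 5-exo-dig onto the alkyne with the C2 aryl group pseudo-equatorial, so C3 should form trans to the aryl group, and the vinyl radical is reduced and protonated to the exocyclic methylene.

Step 6
Reactants: 6 [(2R,3S)-2-ArA-4-methylideneoxolan-3-yl]methanol
Product: 7 [(2R,3S)-2-ArA-4-methylideneoxolan-3-yl]methyl pivalate
Conditions: PivCl, pyridine, DMAP (cat.), CH2Cl2, 0 °C → rt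
Reagents that add atoms: pivaloyl chloride, CC(C)(C)C(Cl)=O
Why: DMAP-catalysed acylation gives a hindered ester without α-hydrogens that screens one face of the methylene group, tolerates borane, base and carbenoid, and is later removed by LiAlH4 in the same step that reduces the C9' ester.

Step 7
Reactants: 8 3-chloro-5-methoxyphenol
Product: 9 1-chloro-3-methoxy-5-(methoxymethoxy)benzene
Conditions: MOMCl, iPr2NEt, CH2Cl2, 0 °C → rt
Reagents that add atoms: chloromethyl methyl ether, COCCl
Why: O-alkylation of the phenol installs the MOM ether as a strong ortho-directing group.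

Step 8
Reactants: 9 1-chloro-3-methoxy-5-(methoxymethoxy)benzene
Product: 11 5-chloro-2-iodo-1-methoxy-3-(methoxymethoxy)benzene, via aryllithium 10 (not isolated)
Conditions: n-BuLi, THF, −78 → −30 °C; then I2, −78 °C → rt
Reagents that add atoms: iodine, II
Why: Directed ortho-metalation: OMOM and OMe should jointly guide n-BuLi to the C–H between them (coordination control, preferred over the chlorine-flanked positions; the lithium ends meta to chlorine, so no aryne can form), and iodine quenches the aryllithium.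

Step 9
Reactants: 11 5-chloro-2-iodo-1-methoxy-3-(methoxymethoxy)benzene
Product: 12 methyl 2-[4-chloro-2-methoxy-6-(methoxymethoxy)phenyl]acetate
Conditions: BrZnCH2CO2Me (from BrCH2CO2Me and Zn in THF), Pd(dba)2 (cat.), P(t-Bu)3 (cat.), THF, rt
Reagents that add atoms: methyl bromoacetate (as its zinc enolate), COC(=O)CBr
Why: Palladium-catalysed Negishi-type α-arylation of the Reformatsky reagent: zerovalent palladium inserts into C–I far faster than into C–Cl, the zinc enolate transmetalates and reductive elimination forms the C3a'–CH2 bond under near-neutral conditions.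

Step 10
Reactants: 12 methyl 2-[4-chloro-2-methoxy-6-(methoxymethoxy)phenyl]acetate
Product: 13 methyl 2-(4-chloro-2-hydroxy-6-methoxyphenyl)acetate
Conditions: HCl (conc., cat.), MeOH, 40 °C
Reagents that add atoms: none
Why: Acid-catalysed acetal methanolysis of the aryl MOM ether; in methanol the methyl ester should persist and not lactonise.

Step 11
Reactants: 13 methyl 2-(4-chloro-2-hydroxy-6-methoxyphenyl)acetate; 14 [4-(benzyloxy)-3-methoxyphenyl]methanol
Product: 15 methyl 2-[2-(ArC-methoxy)-4-chloro-6-methoxyphenyl]acetate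
Conditions: PPh3, DIAD, THF, 0 °C → rt
Reagents that add atoms: none
Why: Mitsunobu etherification of the phenol with the activated primary benzylic alcohol, which avoids the labile electron-rich benzyl halide.

Step 12
Reactants: 7 [(2R,3S)-2-ArA-4-methylideneoxolan-3-yl]methyl pivalate; 15 methyl 2-[2-(ArC-methoxy)-4-chloro-6-methoxyphenyl]acetate
Product: 17 methyl 2-[2-(ArC-methoxy)-6-methoxy-4-{[(2R,3S,4S)-2-ArA-3-(pivaloyloxymethyl)oxolan-4-yl]methyl}phenyl]acetate, via alkyl-9-BBN borane 16 (not isolated)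
Conditions: 9-BBN, THF, 0 °C → rt; then 15, Pd(OAc)2 (cat.), SPhos (cat.), K3PO4 (aq.), THF, 65 °C
Reagents that add atoms: none
Why: Hydroboration then B-alkyl Suzuki–Miyaura coupling: 9-BBN should add boron to the terminal methylene carbon from the face opposite the C3 pivaloyloxymethyl group, so hydrogen reaches C4 anti to that group and C7 ends cis to C9 (C4 S), and the primary alkylborane couples with the aryl chloride under zerovalent palladium/SPhos catalysis to form C7–C6'.

Step 13
Reactants: 17 methyl 2-[2-(ArC-methoxy)-6-methoxy-4-{[(2R,3S,4S)-2-ArA-3-(pivaloyloxymethyl)oxolan-4-yl]methyl}phenyl]acetate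
Product: 18 methyl 2-diazo-2-[2-(ArC-methoxy)-6-methoxy-4-{[(2R,3S,4S)-2-ArA-3-(pivaloyloxymethyl)oxolan-4-yl]methyl}phenyl]acetate
Conditions: p-ABSA, DBU, MeCN, 0 °C → rt
Reagents that add atoms: 4-acetamidobenzenesulfonyl azide, CC(=O)Nc1ccc(cc1)S(=O)(=O)N=[N+]=[N-]
Why: Regitz diazo transfer: DBU deprotonates the arylacetate α-carbon, the enolate adds to the sulfonyl azide and the triazene collapses to the diazo ester and the sulfonamide.

Step 14
Reactants: 18 methyl 2-diazo-2-[2-(ArC-methoxy)-6-methoxy-4-{[(2R,3S,4S)-2-ArA-3-(pivaloyloxymethyl)oxolan-4-yl]methyl}phenyl]acetate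
Product: 20 methyl (2'S,3'S)-trans-2'-ArC-4'-methoxy-6'-{[(2R,3S,4S)-2-ArA-3-(pivaloyloxymethyl)oxolan-4-yl]methyl}-2',3'-dihydrobenzofuran-3'-carboxylate, via cis ester 19 (not isolated)
Conditions: Rh2(PTTL)4 (1 mol%, of the enantiomeric series that gives 19), toluene, −60 °C (18 added slowly); then DBU, 0 → 40 °C
Reagents that add atoms: none
Why: Rh2(PTTL)4, dirhodium tetrakis[N-phthaloyl-tert-leucinate] (a divalent rhodium dimer), decomposes the aryldiazoacetate with loss of N2 to a donor/acceptor carbenoid on the carbon attached to C3a', which inserts into one of the two diastereotopic C–H bonds of the OCH2 group on the C7a' oxygen in a concerted, asynchronous three-centre step, forming C2'–C3'. The closest known reaction is the dirhodium carboxylate catalysed intramolecular C–H insertion of 2-(benzyloxy)aryl diazoacetates to cis-2-aryl-2,3-dihydrobenzofuran-3-carboxylates, followed by base epimerisation. The dihydrofuran ring closes as a 1,5-insertion through a five-membered cyclic transition state (carbenoid carbon, C3a', C7a', O1', CH2), the only ring size the ortho tether allows. C2' is set by the chiral N-phthaloyl-tert-leucinate ligands, which tell the diastereotopic benzylic hydrogens apart (catalyst control, the oxolane stereocentres being remote); C3' is first cis from the concerted geometry and is then equilibrated by DBU through the ester enolate to the more stable trans arrangement, ring opening by β-elimination of the phenoxide being the reverse of a disfavoured 5-endo-trig closure. Site selectivity for the benzylic OCH2 over the equally 1,5-related C4' OCH3 hydrogens is needed and rests on the better stabilisation of developing positive charge at a secondary carbon flanked by oxygen and the electron-rich ArC ring; the other C–H bonds (oxolane C2–H and C5–H2, benzyl ether CH2, pivalate) lie outside a five-membered transition state, and no free OH or alkene is present.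

Step 15
Reactants: 20 methyl (2'S,3'S)-trans-2'-ArC-4'-methoxy-6'-{[(2R,3S,4S)-2-ArA-3-(pivaloyloxymethyl)oxolan-4-yl]methyl}-2',3'-dihydrobenzofuran-3'-carboxylate
Product: 21 [(2'S,3'R)-trans-2'-ArC-6'-{[(2R,3S,4S)-2-ArA-3-(hydroxymethyl)oxolan-4-yl]methyl}-4'-methoxy-2',3'-dihydrobenzofuran-3'-yl]methanol
Conditions: LiAlH4, THF, 0 °C
Reagents that add atoms: none
Why: Hydride reduction turns the C9' methyl ester into the primary alcohol and cleaves the pivalate in the same operation; the trans C2'/C3' relationship is the thermodynamic one and the C3' descriptor changes to R only by priority.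

Step 16
Reactants: 21 [(2'S,3'R)-trans-2'-ArC-6'-{[(2R,3S,4S)-2-ArA-3-(hydroxymethyl)oxolan-4-yl]methyl}-4'-methoxy-2',3'-dihydrobenzofuran-3'-yl]methanol
Product: 22 CNP0242386.1, (2R,3S,4S)-2-(3-hydroxy-4-methoxyphenyl)-3-(hydroxymethyl)-4-{[(2'S,3'R)-2'-(4-hydroxy-3-methoxyphenyl)-3'-(hydroxymethyl)-4'-methoxy-2',3'-dihydrobenzofuran-6'-yl]methyl}oxolane
Conditions: H2 (1 atm), Pd/C, EtOAc, rt
Reagents that add atoms: none
Why: Hydrogenolysis of the two aryl benzyl ethers over Pd/C under neutral conditions at atmospheric pressure should be much faster than cleavage of the benzylic C–O bonds of the oxolane and dihydrobenzofuran rings.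

**Compound list**

1 | 3-(benzyloxy)-4-methoxybenzaldehyde | COc1ccc(C=O)cc1OCc1ccccc1 | starting material
2 | rac-1-[3-(benzyloxy)-4-methoxyphenyl]prop-2-en-1-ol | COc1ccc(C(O)C=C)cc1OCc1ccccc1 | intermediate
3 | (1R)-1-[3-(benzyloxy)-4-methoxyphenyl]prop-2-en-1-ol | COc1ccc([C@H](O)C=C)cc1OCc1ccccc1 | intermediate
4 | 2-(benzyloxy)-1-methoxy-4-[(1R)-1-(prop-2-yn-1-yloxy)prop-2-en-1-yl]benzene | COc1ccc([C@H](OCC#C)C=C)cc1OCc1ccccc1 | intermediate
5 | 2-{(S)-[3-(benzyloxy)-4-methoxyphenyl](prop-2-yn-1-yloxy)methyl}oxirane, both oxirane epimers | COc1ccc([C@H](OCC#C)C2CO2)cc1OCc1ccccc1 | intermediate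
6 | [(2R,3S)-2-[3-(benzyloxy)-4-methoxyphenyl]-4-methylideneoxolan-3-yl]methanol | COc1ccc([C@@H]2OCC(=C)[C@H]2CO)cc1OCc1ccccc1 | intermediate
7 | [(2R,3S)-2-[3-(benzyloxy)-4-methoxyphenyl]-4-methylideneoxolan-3-yl]methyl 2,2-dimethylpropanoate | COc1ccc([C@@H]2OCC(=C)[C@H]2COC(=O)C(C)(C)C)cc1OCc1ccccc1 | intermediate
8 | 3-chloro-5-methoxyphenol | COc1cc(O)cc(Cl)c1 | starting material
9 | 1-chloro-3-methoxy-5-(methoxymethoxy)benzene | COCOc1cc(OC)cc(Cl)c1 | intermediate
10 | [4-chloro-2-methoxy-6-(methoxymethoxy)phenyl]lithium | [Li]c1c(OC)cc(Cl)cc1OCOC | intermediate (not isolated)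
11 | 5-chloro-2-iodo-1-methoxy-3-(methoxymethoxy)benzene | COCOc1cc(Cl)cc(OC)c1I | intermediate
12 | methyl 2-[4-chloro-2-methoxy-6-(methoxymethoxy)phenyl]acetate | COCOc1cc(Cl)cc(OC)c1CC(=O)OC | intermediate
13 | methyl 2-(4-chloro-2-hydroxy-6-methoxyphenyl)acetate | COC(=O)Cc1c(O)cc(Cl)cc1OC | intermediate
14 | [4-(benzyloxy)-3-methoxyphenyl]methanol | COc1cc(CO)ccc1OCc1ccccc1 | starting material
15 | methyl 2-[2-{[4-(benzyloxy)-3-methoxyphenyl]methoxy}-4-chloro-6-methoxyphenyl]acetate | COC(=O)Cc1c(OC)cc(Cl)cc1OCc1ccc(OCc2ccccc2)c(OC)c1 | intermediate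
16 | (2R,3S,4S)-2-[3-(benzyloxy)-4-methoxyphenyl]-4-[(9-borabicyclo[3.3.1]nonan-9-yl)methyl]-3-(pivaloyloxymethyl)oxolane | COc1ccc([C@@H]2OC[C@@H](CB3C4CCCC3CCC4)[C@H]2COC(=O)C(C)(C)C)cc1OCc1ccccc1 | intermediate (not isolated)
17 | methyl 2-[2-{[4-(benzyloxy)-3-methoxyphenyl]methoxy}-6-methoxy-4-{[(2R,3S,4S)-2-[3-(benzyloxy)-4-methoxyphenyl]-3-(pivaloyloxymethyl)oxolan-4-yl]methyl}phenyl]acetate | COc1ccc([C@@H]2OC[C@@H](Cc3cc(OC)c(CC(=O)OC)c(OCc4ccc(OCc5ccccc5)c(OC)c4)c3)[C@H]2COC(=O)C(C)(C)C)cc1OCc1ccccc1 | intermediate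
18 | methyl 2-diazo-2-[2-{[4-(benzyloxy)-3-methoxyphenyl]methoxy}-6-methoxy-4-{[(2R,3S,4S)-2-[3-(benzyloxy)-4-methoxyphenyl]-3-(pivaloyloxymethyl)oxolan-4-yl]methyl}phenyl]acetate | COc1ccc([C@@H]2OC[C@@H](Cc3cc(OC)c(C(=[N+]=[N-])C(=O)OC)c(OCc4ccc(OCc5ccccc5)c(OC)c4)c3)[C@H]2COC(=O)C(C)(C)C)cc1OCc1ccccc1 | intermediate (key-step precursor)
19 | methyl (2'S,3'R)-cis-2'-[4-(benzyloxy)-3-methoxyphenyl]-4'-methoxy-6'-{[(2R,3S,4S)-2-[3-(benzyloxy)-4-methoxyphenyl]-3-(pivaloyloxymethyl)oxolan-4-yl]methyl}-2',3'-dihydrobenzofuran-3'-carboxylate | COc1ccc([C@@H]2OC[C@@H](Cc3cc(OC)c4c(c3)O[C@H](c3ccc(OCc5ccccc5)c(OC)c3)[C@@H]4C(=O)OC)[C@H]2COC(=O)C(C)(C)C)cc1OCc1ccccc1 | intermediate (not isolated)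
20 | methyl (2'S,3'S)-trans-2'-[4-(benzyloxy)-3-methoxyphenyl]-4'-methoxy-6'-{[(2R,3S,4S)-2-[3-(benzyloxy)-4-methoxyphenyl]-3-(pivaloyloxymethyl)oxolan-4-yl]methyl}-2',3'-dihydrobenzofuran-3'-carboxylate | COc1ccc([C@@H]2OC[C@@H](Cc3cc(OC)c4c(c3)O[C@H](c3ccc(OCc5ccccc5)c(OC)c3)[C@H]4C(=O)OC)[C@H]2COC(=O)C(C)(C)C)cc1OCc1ccccc1 | intermediate (key-step product)
21 | [(2'S,3'R)-trans-2'-[4-(benzyloxy)-3-methoxyphenyl]-6'-{[(2R,3S,4S)-2-[3-(benzyloxy)-4-methoxyphenyl]-3-(hydroxymethyl)oxolan-4-yl]methyl}-4'-methoxy-2',3'-dihydrobenzofuran-3'-yl]methanol | COc1ccc([C@@H]2OC[C@@H](Cc3cc(OC)c4c(c3)O[C@H](c3ccc(OCc5ccccc5)c(OC)c3)[C@H]4CO)[C@H]2CO)cc1OCc1ccccc1 | intermediate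
22 | CNP0242386.1, (2R,3S,4S)-2-(3-hydroxy-4-methoxyphenyl)-3-(hydroxymethyl)-4-{[(2'S,3'R)-2'-(4-hydroxy-3-methoxyphenyl)-3'-(hydroxymethyl)-4'-methoxy-2',3'-dihydrobenzofuran-6'-yl]methyl}oxolane | COc1ccc([C@@H]2OC[C@@H](Cc3cc(OC)c4c(c3)O[C@H](c3ccc(O)c(OC)c3)[C@H]4CO)[C@H]2CO)cc1O | target

**Step count and risks**

Total steps: 16. Longest linear sequence: 11 steps (steps 1–6 and 12–16, from 1 to 22); the ring B branch (steps 7–11, then 12–16) is 10 steps.

Steps most likely to fail:

1. Step 14. The twisted, doubly ortho-substituted aryl carbenoid may be discriminated poorly by the catalyst, may pair badly with the chiral oxolane, or may partly insert into the C4' OCH3 group, giving C2' epimers and regioisomers that are hard to separate. Fallback: carry out the insertion before the fragments are joined, on an achiral substrate closest to precedent. Setting out from 15, diazo transfer (p-ABSA, DBU, MeCN) would give the chloroaryl diazoacetate F1. Rh2(PTTL)4 (the enantiomer found to deliver F2) in toluene and then DBU would give, by way of the cis chloro ester F2, the trans chloro ester F3, whose enantiomeric purity could be raised by crystallisation or chiral chromatography. B-alkyl Suzuki coupling of F3 with borane 16 (Pd(OAc)2, SPhos, K3PO4) would then rejoin the route at 20.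

2. Step 12. The borane may approach the methylene face syn to the pivaloyloxymethyl group and erode the 3,4-cis relationship, or oxidative addition to the electron-rich aryl chloride may be too slow against protodeboronation of the alkylborane. Fallback: let the radical ring closure set C4 and form C7–C6' earlier. Setting out from 5 and 15, copper-free Sonogashira coupling (PdCl2(MeCN)2, XPhos, Cs2CO3, MeCN) would give the aryl alkyne F4. Semi-hydrogenation (H2, Pd/CaCO3 poisoned with Pb(OAc)2, quinoline) would give the Z-styrenyl ether F5. Cp2TiCl-mediated epoxide opening and 5-exo-trig cyclisation onto the styrene (Beckwith–Houk chair transition state, C3/C4 cis, benzylic radical reduced and protonated) would give the oxolane alcohol F6. Pivaloylation of F6 (PivCl, pyridine) would rejoin the route at 17.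

3. Step 13. Deprotonation of the 2,6-dialkoxyarylacetate by DBU may be too slow (electron-rich aryl ring twisted out of conjugation), so that diazo transfer stalls. Fallback: deformylative Regitz diazo transfer through an activated derivative. Setting out from 17, LiN(iPr)2 (THF, −78 °C; the pivalate has no α-hydrogen) and 2,2,2-trifluoroethyl formate would give the α-formyl ester F7. p-ABSA with Et3N would then transfer the diazo group with loss of the formyl group as the N-formyl sulfonamide, rejoining the route at 18.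

**Further compounds**

F1 | step 14 | methyl 2-[2-{[4-(benzyloxy)-3-methoxyphenyl]methoxy}-4-chloro-6-methoxyphenyl]-2-diazoacetate | COC(=O)C(=[N+]=[N-])c1c(OC)cc(Cl)cc1OCc1ccc(OCc2ccccc2)c(OC)c1
F2 | step 14 | methyl (2S,3R)-cis-2-[4-(benzyloxy)-3-methoxyphenyl]-6-chloro-4-methoxy-2,3-dihydrobenzofuran-3-carboxylate | Clc1cc(OC)c2c(c1)O[C@H](c1ccc(OCc3ccccc3)c(OC)c1)[C@@H]2C(=O)OC
F3 | step 14 | methyl (2S,3S)-trans-2-[4-(benzyloxy)-3-methoxyphenyl]-6-chloro-4-methoxy-2,3-dihydrobenzofuran-3-carboxylate | Clc1cc(OC)c2c(c1)O[C@H](c1ccc(OCc3ccccc3)c(OC)c1)[C@H]2C(=O)OC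
F4 | step 12 | methyl 2-[2-{[4-(benzyloxy)-3-methoxyphenyl]methoxy}-4-{3-[(S)-[3-(benzyloxy)-4-methoxyphenyl](oxiran-2-yl)methoxy]prop-1-yn-1-yl}-6-methoxyphenyl]acetate | COc1ccc([C@H](OCC#Cc2cc(OC)c(CC(=O)OC)c(OCc3ccc(OCc4ccccc4)c(OC)c3)c2)C2CO2)cc1OCc1ccccc1
F5 | step 12 | methyl 2-[2-{[4-(benzyloxy)-3-methoxyphenyl]methoxy}-4-{(Z)-3-[(S)-[3-(benzyloxy)-4-methoxyphenyl](oxiran-2-yl)methoxy]prop-1-en-1-yl}-6-methoxyphenyl]acetate | COc1ccc([C@H](OC/C=C\c2cc(OC)c(CC(=O)OC)c(OCc3ccc(OCc4ccccc4)c(OC)c3)c2)C2CO2)cc1OCc1ccccc1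
F6 | step 12 | methyl 2-[2-{[4-(benzyloxy)-3-methoxyphenyl]methoxy}-4-{[(2R,3S,4S)-2-[3-(benzyloxy)-4-methoxyphenyl]-3-(hydroxymethyl)oxolan-4-yl]methyl}-6-methoxyphenyl]acetate | COc1ccc([C@@H]2OC[C@@H](Cc3cc(OC)c(CC(=O)OC)c(OCc4ccc(OCc5ccccc5)c(OC)c4)c3)[C@H]2CO)cc1OCc1ccccc1
F7 | step 13 | methyl 2-[2-{[4-(benzyloxy)-3-methoxyphenyl]methoxy}-6-methoxy-4-{[(2R,3S,4S)-2-[3-(benzyloxy)-4-methoxyphenyl]-3-(pivaloyloxymethyl)oxolan-4-yl]methyl}phenyl]-3-oxopropanoate (α-formyl ester, epimers and enol) | COc1ccc([C@@H]2OC[C@@H](Cc3cc(OC)c(C(C=O)C(=O)OC)c(OCc4ccc(OCc5ccccc5)c(OC)c4)c3)[C@H]2COC(=O)C(C)(C)C)cc1OCc1ccccc1
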